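## The problem

Euchrenone a17 (18) is a flavanone: ring A is fused to the dihydropyranone ring C, and C2 carries ring B, which is itself a 2,2-dimethylchroman. The skeleton is therefore two benzopyrans joined by the single bond from C2 to C1′. C2 (S) is the only stereocentre, so nothing in the molecule can relay it and it must come from a chiral catalyst or a resolution. It is also fragile: O1 is β to the C4 carbonyl, so base opens ring C to the 2′-hydroxychalcone, and C2 is benzylic to a ring with an ether oxygen para to it, so strong acid can ionise the C2–O1 bond. Ring A is contiguously tetrasubstituted (C4a acyl, C8a–O1, C8 prenyl, C7 OH), and the prenyl group has to sit on C8, not on the equally ortho C6. The free 7-OH beside the trisubstituted olefin is an ortho-prenylphenol, which acids cyclise to a further dihydropyran, so the end of the synthesis must be neutral and preferably free of deprotections. The enabling feature is the 1,2-relationship on ring A between O7 and the prenyl CH2 on C8: the atoms O7–C7–C8–CH2–CH=C(CH3)2 are exactly what a [3,3] shift of a 7-O-(2-methylbut-3-en-2-yl) ether leaves behind, with the phenol released in the same event.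

## Retrosynthesis

**18 to 16.** The C8–CH2 bond is cut and the prenyl group is returned, transposed, to O7 as the tertiary allyl ether 16, an isomer of the target. The neighbouring cuts are weaker. Direct C-prenylation of the phenoxide of 12 needs base and gives O-, C6- and C8-alkylation together. Cross-coupling at C8 needs a regioselective halogenation and a protected phenol. Carrying the prenyl group from the start exposes it to every acidic step. The precursor has no C-substituent on ring A and hides the phenol. The forward reaction must prefer C8 to C6 and must run without acid or base; it passes through dienone 17.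

**16 to 12 and 15.** The O7–C(CH3)2 bond is cut. A tertiary allyl ether cannot be made by direct displacement, but allylpalladium chemistry delivers it from phenol 12 and the mixed carbonate 15. Carbonate 15 comes in one step from 2-methylbut-3-en-2-ol (13) through its lithium alkoxide 14. The forward reaction must attack the substituted allyl terminus and must generate no base stronger than the phenoxide.

**12 to 11, then to 4 and 10.** After the silyl ether is restored (11), the C2–C1′ bond is cut. This divides the molecule into two achiral halves of similar size, chromone 4 and boronic acid 10, and the only stereocentre is created as they join. The competing cut at O1–C2 (aldol condensation to a chalcone, then oxa-Michael closure) would need an asymmetric cyclisation that is less developed for unactivated chalcones. The triisopropylsilyl group keeps the chromone soluble and electrophilic and is removed by buffered fluoride, which C2 tolerates.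

**4 to 2 to 1.** The O1–C2 and C2–C3 bonds of the chromone are cut. C2 is a one-carbon unit from an amide acetal, added to the methyl ketone of 2 through enaminone 3. Ketone 2 is the 4-O-silyl ether of 2,4-dihydroxyacetophenone (1), where the chelated 2-OH needs no protection.

**10 to 7, then to 5 and 6.** The C–B bond is traced to bromide 7 through aryllithium 8 and borate 9. In 7 the O–C(CH3)2 and aryl–CH2 bonds of the dihydropyran are cut, giving 4-bromophenol (5) and isoprene (6). This acid-catalysed annulation is placed at the very start, on a substrate that acid cannot harm, so no acid is needed after the prenyl group arrives.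

## Roads not taken

Alternative 1: Ring C is cut around the carbonyl at C4a–C4, C4–C3 and O1–C2. In the forward step the iodophenol A2, carbon monoxide and the arylacetylene A3 are joined with PdCl2(PPh3)2 and diethylamine to give the flavone A1. In bonds formed per operation this is the most efficient construction of ring C among the four plans, and the prenyl regiochemistry is settled on a simple resorcinol. Its weakness is that A1 is flat at C2. The only stereocentre would have to come from an enantioselective conjugate reduction of a 2-arylchromone that also contains a trisubstituted olefin and a reducible ketone, which is less settled than conjugate arylation. A2 needs its own regiocontrolled prenylation and iodination, and aurone formation by five-membered closure can compete. The methoxymethyl group would finally have to leave under acid from an ortho-prenylphenol. The chosen plan is less convergent at ring C, but it makes the stereocentre in the step that joins the halves and ends without a deprotection.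

Alternative 2: The O–C(CH3)2 bond of the ring B chroman is cut. The diprenyl flavanone A4 would be cyclised with a mild acid such as Bi(OTf)3 to the acetate A5, which is then deacetylated. The route is biomimetic and would also give access to the uncyclised diprenyl congeners, which the chosen plan cannot offer. For this target the weaknesses are serious. The acid must activate the 3′-prenyl olefin while an almost identical 8-prenyl olefin survives, and the acetate only stops O7 from cyclising, not the olefin from being protonated. The free 4′-OH para to C2 in A4 makes the stereocentre labile through a quinone methide. The final acetate cleavage needs a base or nucleophile next to a base-sensitive flavanone. Building A4 enantioselectively also needs a prenylated, phenol-protected ring B partner and one more protecting group. The chosen plan closes the same ring in step 3 on 4-bromophenol, where acid is harmless.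

Alternative 3: The C2–C1′ bond is cut as in the chosen plan, but with the prenyl group already on the chromone. Chromone A6 and boronic acid 10 would combine under [RhCl(C2H4)2]2, a chiral diene and substoichiometric aqueous KOH to give A7. This is the most convergent of the plans. It fixes the prenyl position early on cheap material, where an unwanted C6 isomer costs little, and it needs no late thermal step. In convergence and regiochemical security it is at least as good as the chosen plan. Its weak point is the end: the methoxymethyl group of A7 must be removed with acid from a molecule that contains both an ortho-prenylphenol and an acid-labile para-alkoxybenzylic C2–O1 bond. The prenyl olefin must also pass through chromone formation and an aqueous-base rhodium step, and the arylation runs on a chromone with a substituent next to O1. Against this the chosen plan offers a last step that is a neutral isomerisation with nothing to remove afterwards, a prenyl olefin that never meets acid or base, and an arylation on an unhindered chromone. Its price is the C8 against C6 question late in the route; the fallback for step 9 borrows the early-prenyl idea if that price is too high.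

Key step: step 9

Assumption: with chromones the palladium pyridine-oxazoline catalyst is taken to show the same facial preference as with 3-substituted cyclohexenones, which makes the (R)-ligand the one that leads to the (S)-flavanone; the configuration of 11 would be confirmed chiroptically before material is carried on, and the enantiomeric ligand is equally available.

## Route

Step 1
Reactants: 1 2,4-dihydroxyacetophenone
Product: 2 1-[2-hydroxy-4-(triisopropylsilyloxy)phenyl]ethanone
Conditions: TIPSCl (1.05 equiv), imidazole, DMF, 0 → 23 °C
Reagents that add atoms: triisopropylsilyl chloride, CC(C)[Si](Cl)(C(C)C)C(C)C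
Why: Selective phenol silylation: the 2-OH is tied up in a hydrogen bond to the acetyl carbonyl and is hindered, so the bulky chloride should react only at the 4-OH. The triisopropylsilyl aryl ether is chosen because it should survive the amide acetal, brief aqueous acid and the later palladium step, yet leave with buffered fluoride.

Step 2
Reactants: 2 1-[2-hydroxy-4-(triisopropylsilyloxy)phenyl]ethanone
Product: 4 7-(triisopropylsilyloxy)-4H-chromen-4-one, via enaminone 3 (not isolated)
Conditions: Me2NCH(OMe)2, PhMe, 90 °C; concentrate; then conc. aq HCl, CH2Cl2, 23 °C
Reagents that add atoms: N,N-dimethylformamide dimethyl acetal, COC(OC)N(C)C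
Why: Enaminone condensation of the methyl ketone with the amide acetal, then acid-induced addition of the phenol to the vinylogous amide with loss of dimethylamine, is the standard chromone synthesis from 2-hydroxyacetophenones. Aryl silyl ethers tolerate the short exposure to aqueous acid.

Step 3
Reactants: 5 4-bromophenol; 6 isoprene
Product: 7 6-bromo-2,2-dimethylchroman
Conditions: AgOTf (5 mol %), ClCH2CH2Cl, 23 → 50 °C
Reagents that add atoms: none
Why: Acid-catalysed phenol–diene annulation: Friedel–Crafts prenylation ortho to the hydroxyl (para is blocked by bromine), then Markovnikov hydroalkoxylation of the prenyl olefin through the tertiary cation, closes the 2,2-dimethyl dihydropyran. AgOTf acts as a mild Lewis acid and latent source of triflic acid.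

Step 4
Reactants: 7 6-bromo-2,2-dimethylchroman
Product: 10 (2,2-dimethylchroman-6-yl)boronic acid, via aryllithium 8 (not isolated), via lithium triisopropoxyborate 9 (not isolated)
Conditions: n-BuLi, THF, −78 °C; B(OiPr)3, −78 → 23 °C; aq HCl
Reagents that add atoms: triisopropyl borate, CC(C)OB(OC(C)C)OC(C)C; water, O
Why: Bromine–lithium exchange, trapping with a trialkyl borate and hydrolysis is the routine path to arylboronic acids. The alkyl aryl ether of the chroman is inert to n-BuLi at low temperature.

Step 5
Reactants: 4 7-(triisopropylsilyloxy)-4H-chromen-4-one; 10 (2,2-dimethylchroman-6-yl)boronic acid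
Product: 11 (S)-2-(2,2-dimethylchroman-6-yl)-7-(triisopropylsilyloxy)chroman-4-one
Conditions: 10 (2 equiv), Pd(OCOCF3)2 (5 mol %), (R)-t-BuPyOx [(R)-4-tert-butyl-2-(pyridin-2-yl)-4,5-dihydrooxazole] (6 mol %), NH4PF6 (30 mol %), H2O (5 equiv), ClCH2CH2Cl, 60 °C
Reagents that add atoms: none
Why: Palladium-catalysed asymmetric conjugate addition of an arylboronic acid to a chromone: transmetalation gives a cationic aryl complex of divalent palladium, the C2=C3 bond inserts, and water protonates the palladium enolate. The tert-butyl group of the (R)-ligand shields one face of the enone in the insertion and should set C2 as S. The medium is neither basic nor strongly acidic, so the chromone is not ring-opened and the silyl ether should stay.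

Step 6
Reactants: 11 (S)-2-(2,2-dimethylchroman-6-yl)-7-(triisopropylsilyloxy)chroman-4-one
Product: 12 (S)-2-(2,2-dimethylchroman-6-yl)-7-hydroxychroman-4-one
Conditions: Bu4NF, AcOH, THF, 0 °C
Reagents that add atoms: none
Why: Fluoride cleavage of an aryl silyl ether. Acetic acid buffers the phenoxide so that ring C is not opened to the chalcone (retro-oxa-Michael), which would racemise C2.

Step 7
Reactants: 13 2-methylbut-3-en-2-ol
Product: 15 tert-butyl 2-methylbut-3-en-2-yl carbonate, via lithium alkoxide 14 (not isolated)
Conditions: n-BuLi, THF, −78 → 0 °C; Boc2O, 0 → 23 °C; H2O
Reagents that add atoms: di-tert-butyl dicarbonate, CC(C)(C)OC(=O)OC(=O)OC(C)(C)C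
Why: Acylation of a lithium tert-alkoxide with the dicarbonate is the usual preparation of mixed tert-butyl allyl carbonates. The tertiary alkoxide is formed first because the neutral alcohol is too hindered to react cleanly.

Step 8
Reactants: 12 (S)-2-(2,2-dimethylchroman-6-yl)-7-hydroxychroman-4-one; 15 tert-butyl 2-methylbut-3-en-2-yl carbonate
Product: 16 (S)-2-(2,2-dimethylchroman-6-yl)-7-[(2-methylbut-3-en-2-yl)oxy]chroman-4-one
Conditions: Pd(PPh3)4 (5 mol %), 15 (1.5 equiv), THF, 0 °C
Reagents that add atoms: none
Why: Tsuji–Trost O-allylation: zerovalent palladium ionises the carbonate with loss of CO2, the tert-butoxide released deprotonates the acidic 7-OH, and the phenoxide attacks the more substituted allyl terminus under kinetic control at 0 °C to give the tertiary ether. The reaction is stopped before the catalyst can equilibrate this ether to the linear prenyl ether. No base stronger than the phenoxide persists, so C2 should be untouched.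

Step 9
Reactants: 16 (S)-2-(2,2-dimethylchroman-6-yl)-7-[(2-methylbut-3-en-2-yl)oxy]chroman-4-one
Product: 18 euchrenone a17 [(S)-2-(2,2-dimethylchroman-6-yl)-7-hydroxy-8-(3-methylbut-2-enyl)chroman-4-one], via dienone 17 (not isolated)
Conditions: degassed PhMe, 120 °C, sealed tube
Reagents that add atoms: none
Why: This is an aromatic Claisen rearrangement of a 1,1-dimethylallyl aryl ether, a known route to ortho-prenylphenols. In a concerted, chair-like [3,3] shift the O7–C(CH3)2 bond breaks while the terminal CH2 bonds to C8, giving the 8-prenyl cyclohexadienone 17, which enolises at once to phenol 18; because the allyl unit is transposed, the tertiary ether delivers the linear 3-methylbut-2-enyl group directly. No ring is closed and no lasting stereocentre is made: the sp3 C8 of 17 disappears on tautomerisation, and C2 is a spectator in a neutral medium, so its S configuration should be carried through. The tertiary ether should rearrange well below the temperature a primary allyl ether needs, since cleavage of the congested O–C bond is eased by the two methyl groups. The selectivity required is C8 over C6, and it rests on bond fixation in ring A: the vinylogous ester conjugation O1–C8a=C4a–C4=O favours the Kekulé structure with a C7=C8 double bond, the bias that directs 7-allyloxy chromones, chromanones and coumarins to C8. Any C6 isomer would be removed by chromatography, and any phenol 12 formed by loss of isoprene would be returned to step 8. Acid is excluded and heating is ended at full conversion so that the ortho-prenylphenol does not cyclise onto its olefin.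

## Compound list

1 | 2,4-dihydroxyacetophenone | CC(=O)c1ccc(O)cc1O | starting material
2 | 1-[2-hydroxy-4-(triisopropylsilyloxy)phenyl]ethanone | CC(=O)c1ccc(O[Si](C(C)C)(C(C)C)C(C)C)cc1O | intermediate
3 | (E)-3-(dimethylamino)-1-[2-hydroxy-4-(triisopropylsilyloxy)phenyl]prop-2-en-1-one | CN(C)/C=C/C(=O)c1ccc(O[Si](C(C)C)(C(C)C)C(C)C)cc1O | intermediate
4 | 7-(triisopropylsilyloxy)-4H-chromen-4-one | O=c1ccoc2cc(O[Si](C(C)C)(C(C)C)C(C)C)ccc12 | intermediate
5 | 4-bromophenol | Oc1ccc(Br)cc1 | starting material
6 | isoprene | C=CC(C)=C | starting material
7 | 6-bromo-2,2-dimethylchroman | CC1(C)CCc2cc(Br)ccc2O1 | intermediate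
8 | (2,2-dimethylchroman-6-yl)lithium | [Li]c1ccc2c(c1)CCC(C)(C)O2 | intermediate
9 | lithium (2,2-dimethylchroman-6-yl)triisopropoxyborate | [Li+].CC(C)O[B-](OC(C)C)(OC(C)C)c1ccc2c(c1)CCC(C)(C)O2 | intermediate
10 | (2,2-dimethylchroman-6-yl)boronic acid | OB(O)c1ccc2c(c1)CCC(C)(C)O2 | intermediate
11 | (S)-2-(2,2-dimethylchroman-6-yl)-7-(triisopropylsilyloxy)chroman-4-one | CC(C)[Si](Oc1ccc2c(c1)O[C@H](c1ccc3c(c1)CCC(C)(C)O3)CC2=O)(C(C)C)C(C)C | intermediate
12 | (S)-2-(2,2-dimethylchroman-6-yl)-7-hydroxychroman-4-one | Oc1ccc2c(c1)O[C@H](c1ccc3c(c1)CCC(C)(C)O3)CC2=O | intermediate
13 | 2-methylbut-3-en-2-ol | CC(C)(O)C=C | starting material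
14 | lithium 2-methylbut-3-en-2-olate | [Li+].[O-]C(C)(C)C=C | intermediate
15 | tert-butyl 2-methylbut-3-en-2-yl carbonate | C=CC(C)(C)OC(=O)OC(C)(C)C | intermediate
16 | (S)-2-(2,2-dimethylchroman-6-yl)-7-[(2-methylbut-3-en-2-yl)oxy]chroman-4-one | C=CC(C)(C)Oc1ccc2c(c1)O[C@H](c1ccc3c(c1)CCC(C)(C)O3)CC2=O | intermediate
17 | (2S)-2-(2,2-dimethylchroman-6-yl)-8-(3-methylbut-2-enyl)-2,3-dihydro-4H-chromene-4,7(8H)-dione | CC(C)=CCC1C(=O)C=CC2=C1O[C@H](c1ccc3c(c1)CCC(C)(C)O3)CC2=O | intermediate
18 | euchrenone a17, (S)-2-(2,2-dimethylchroman-6-yl)-7-hydroxy-8-(3-methylbut-2-enyl)chroman-4-one | CC(C)=CCc1c(O)ccc2c1O[C@H](c1ccc3c(c1)CCC(C)(C)O3)CC2=O | target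

## Step count and risks

Total: 9 steps. Longest linear sequence: 6 steps (steps 1, 2, 5, 6, 8, 9 from 2,4-dihydroxyacetophenone; the ring B branch through steps 3, 4, 5, 6, 8, 9 is equally long).

**Step 9 (key step).** The most likely failure is migration of the allyl unit to C6 as well as C8, because bond fixation in a ring fused to a saturated pyranone is weaker than in a fully conjugated chromone or coumarin. The second is thermal fragmentation of the tertiary ether to phenol 12 and isoprene. A change of conditions (Eu(fod)3 in CHCl3 at lower temperature) would be tried first. The fallback moves the rearrangement one stage earlier and sets out from chromone 4. Buffered Bu4NF gives 7-hydroxychromone F1. Pd(PPh3)4 with carbonate 15 gives 7-[(2-methylbut-3-en-2-yl)oxy]chromone F2. Heating in toluene should give 7-hydroxy-8-(3-methylbut-2-enyl)chromone F3, where the aromatic pyranone gives the strongest C7–C8 fixation and any isomer is removed on early material. TIPSCl and imidazole give the silyl ether F4. Conjugate addition of 10 under the conditions of step 5 gives the (S)-8-prenyl-7-silyloxy flavanone F5. Buffered Bu4NF then returns the route at 18, still without acid.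

**Step 5.** Enantioselectivity or conversion may be insufficient, because the 7-oxygenated chromone inserts slowly and the electron-rich boronic acid is prone to protodeboronation and homocoupling; the assumed sense of induction is a further uncertainty. The fallback gives up catalyst control in the C–C bond formation and sets out from 4 and 10. Addition with an achiral catalyst (Pd(OCOCF3)2 with 2,2′-bipyridine) gives the racemic silyl flavanone F6. This is resolved kinetically by asymmetric transfer hydrogenation with RuCl[(R,R)-TsDPEN](p-cymene) in HCO2H/Et3N, which should reduce the (R)-ketone to the cis-(2R,4R)-flavan-4-ol F7 and leave the (S)-ketone. After chromatography this is compound 11, where the route resumes.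

**Step 8.** The phenoxide may attack the unsubstituted allyl terminus, or the catalyst may isomerise the branched ether to the linear prenyl ether, and the para-acyl phenoxide is a weak nucleophile. The fallback sets out from 12. Copper-catalysed propargylation with 3-chloro-3-methylbut-1-yne (CuCl2·2H2O, DBU, MeCN, 0 °C) gives the 1,1-dimethylpropargyl ether F8. Semi-hydrogenation over Pd/CaCO3 poisoned with Pb(OAc)2 and quinoline returns the route at 16.

**Step 3.** Ring alkylation of the deactivated bromophenol may be sluggish, with oligomerisation of isoprene and O-alkylation competing. The fallback sets out from 5. Condensation with 3-methylbut-2-enoic acid in P2O5/MeSO3H (ester formation, Fries-type acylation, oxa-Michael closure) gives 6-bromo-2,2-dimethylchroman-4-one F9. Ionic deoxygenation with Et3SiH in CF3CO2H returns the route at 7.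

## Further compounds

F1 | step 9 | 7-hydroxy-4H-chromen-4-one | O=c1ccoc2cc(O)ccc12
F2 | step 9 | 7-[(2-methylbut-3-en-2-yl)oxy]-4H-chromen-4-one | C=CC(C)(C)Oc1ccc2c(c1)occc2=O
F3 | step 9 | 7-hydroxy-8-(3-methylbut-2-enyl)-4H-chromen-4-one | CC(C)=CCc1c(O)ccc2c1occc2=O
F4 | step 9 | 8-(3-methylbut-2-enyl)-7-(triisopropylsilyloxy)-4H-chromen-4-one | CC(C)=CCc1c(O[Si](C(C)C)(C(C)C)C(C)C)ccc2c1occc2=O
F5 | step 9 | (S)-2-(2,2-dimethylchroman-6-yl)-8-(3-methylbut-2-enyl)-7-(triisopropylsilyloxy)chroman-4-one | CC(C)=CCc1c(O[Si](C(C)C)(C(C)C)C(C)C)ccc2c1O[C@H](c1ccc3c(c1)CCC(C)(C)O3)CC2=O
F6 | step 5 | racemic 2-(2,2-dimethylchroman-6-yl)-7-(triisopropylsilyloxy)chroman-4-one | CC(C)[Si](Oc1ccc2c(c1)OC(c1ccc3c(c1)CCC(C)(C)O3)CC2=O)(C(C)C)C(C)C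
F7 | step 5 | (2R,4R)-2-(2,2-dimethylchroman-6-yl)-7-(triisopropylsilyloxy)chroman-4-ol | CC(C)[Si](Oc1ccc2c(c1)O[C@@H](c1ccc3c(c1)CCC(C)(C)O3)C[C@H]2O)(C(C)C)C(C)C
F8 | step 8 | (S)-2-(2,2-dimethylchroman-6-yl)-7-[(2-methylbut-3-yn-2-yl)oxy]chroman-4-one | C#CC(C)(C)Oc1ccc2c(c1)O[C@H](c1ccc3c(c1)CCC(C)(C)O3)CC2=O
F9 | step 3 | 6-bromo-2,2-dimethylchroman-4-one | CC1(C)CC(=O)c2cc(Br)ccc2O1
A1 | alternative 1 | 2-(2,2-dimethylchroman-6-yl)-7-(methoxymethoxy)-8-(3-methylbut-2-enyl)-4H-chromen-4-one | CC(C)=CCc1c(OCOC)ccc2c1OC(c1ccc3c(c1)CCC(C)(C)O3)=CC2=O
A2 | alternative 1 | 6-iodo-3-(methoxymethoxy)-2-(3-methylbut-2-enyl)phenol | CC(C)=CCc1c(OCOC)ccc(I)c1O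
A3 | alternative 1 | 6-ethynyl-2,2-dimethylchroman | C#Cc1ccc2c(c1)CCC(C)(C)O2
A4 | alternative 2 | (S)-7-acetoxy-2-[4-hydroxy-3-(3-methylbut-2-enyl)phenyl]-8-(3-methylbut-2-enyl)chroman-4-one | CC(C)=CCc1c(OC(C)=O)ccc2c1O[C@H](c1ccc(O)c(CC=C(C)C)c1)CC2=O
A5 | alternative 2 | (S)-7-acetoxy-2-(2,2-dimethylchroman-6-yl)-8-(3-methylbut-2-enyl)chroman-4-one | CC(C)=CCc1c(OC(C)=O)ccc2c1O[C@H](c1ccc3c(c1)CCC(C)(C)O3)CC2=O
A6 | alternative 3 | 7-(methoxymethoxy)-8-(3-methylbut-2-enyl)-4H-chromen-4-one | CC(C)=CCc1c(OCOC)ccc2c1occc2=O
A7 | alternative 3 | (S)-2-(2,2-dimethylchroman-6-yl)-7-(methoxymethoxy)-8-(3-methylbut-2-enyl)chroman-4-one | CC(C)=CCc1c(OCOC)ccc2c1O[C@H](c1ccc3c(c1)CCC(C)(C)O3)CC2=O
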